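(Readings and results are simulated with constants of no real substance, noise included.)

I had to read this flask at 4.0 h, but in the earlier runs the left-handed substrate had nearly stopped falling well before the last reading, so I counted how far a run gets rather than how long it takes.

all flasks: left-handed substrate 0.10 M; right-handed substrate 0.10 M
- winter: partner 0.40 equiv; protic impurity 0.10 M; free catalyst 0.1 mol%; run made earlier
- midnight: partner 1.6 equiv; protic impurity 0.10 M; free catalyst 0.1 mol%; run made earlier
- spring: partner 0.80 equiv; protic impurity 0.10 M; free catalyst 0.2 mol%; run made earlier
- flask: partner 0.800 equiv; protic impurity 0.100 M; free catalyst 0.1 mol%; time 4.0 h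

| run | time / h | right-handed substrate / % | left-handed substrate / % |
|---|---|---|---|
| winter | 0.417 | 49.8 | 43.2 |
| winter | 0.833 | 49.7 | 42.3 |
| winter | 1.33 | 49.5 | 40.4 |
| winter | 1.50 | 47.0 | 39.7 |
| winter | 2.00 | 49.0 | 40.3 |
| winter | 2.50 | 48.5 | 40.3 |
| midnight | 0.167 | 47.7 | 39.9 |
| midnight | 0.500 | 48.6 | 32.4 |
| midnight | 0.833 | 47.1 | 29.3 |
| midnight | 1.33 | 48.0 | 31.4 |
| midnight | 2.00 | 46.8 | 29.9 |
| midnight | 2.50 | 45.0 | 27.5 |
| spring | 0.200 | 46.5 | 37.6 |
| spring | 0.333 | 47.7 | 34.7 |
| spring | 0.667 | 48.2 | 30.6 |
| spring | 1.33 | 46.8 | 29.7 |
| spring | 2.50 | 47.2 | 28.1 |

(scatter of a reading: 1 percentage point)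

* whether the excess of right-handed substrate over left-handed substrate among what is left of the two reaches 98 % by 4.0 h (no / yes)
* the highest excess of right-handed substrate over left-handed substrate among what is left of the two up to 4.0 h

- free catalyst is single-handed; left-handed substrate and right-handed substrate are mirror images of each other, charged as a racemate, each of them at the stated concentration
- the analysis behind the earlier runs scatters by 1 percentage point, standard deviation

I took as reach z the natural logarithm of right-handed over left-handed substrate at the last reading, which counts the lifetimes by which the left-handed substrate has fallen behind; the excess is then (e^z − 1)/(e^z + 1). These readings gave 0.185 for winter, 0.492 for midnight and 0.519 for spring. Midnight and spring share one product of catalyst loading and partner equivalents, and their reaches stood close together. From winter to midnight that product grew 4.00-fold, so I set z proportional to the product raised to n = 0.705, the reach exponent. This flask has 2.00 times the winter product, which gave me z = 0.302 and an excess of 15.0 %. Reaching 98 % needs z = 4.60, far more than that, so I answered no.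

The forecast answered no and expected the excess to “level off near” 13 %, a little below my figure. The flask gave no, with a top of 17.1 %.

    free catalyst + left-handed substrate ⇌ catalyst intermediate A (K = 24.0 /M, k = 309 /M/s)
    free catalyst + right-handed substrate ⇌ catalyst intermediate B (K = 6.83 /M, k = 777 /M/s)
    partner + catalyst intermediate A → free catalyst + left-handed product (k = 7.62 /M/s)
    partner + catalyst intermediate B → free catalyst + right-handed product (k = 2.42 /M/s)
    left-handed product ⇌ right-handed product (k = 5.54 × 10⁻⁴ /s)
    partner + protic impurity → quenched reagent (k = 0.00110 /M/s)
    2 partner → self-condensation product (k = 0.00745 /M/s)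

That top is a reach of 0.346. By 4.00 h this flask, with partner as limiting reagent, held 0.0144 % of its partner. That the excess in this flask favours the right-handed substrate is owed to two steps acting together: at 4.0 h it stands at 17.1 %, but at −13.7 % without the back reaction of catalyst intermediate B to free catalyst and right-handed substrate, and at −6.47 % without the path from free catalyst and left-handed substrate to catalyst intermediate A.

With 0.25 mol% of free catalyst, a neighbour flask has 1.25 times the midnight product, so n gives z = 0.576 and an excess of 28.0 %; that flask gave 27.0 %.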